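**Retrosynthetic overview**
1. The last events are closure of the 4-pyranone (O1–C2) and loss of all acetals from an α-formyl deoxybenzoin. Only the future O1 carries the very labile THP group, and this fixes the 6-prenyl (not 8-prenyl) isomer.
2. Key disconnection at C2–C3 and C3–C1′: the α-formyl deoxybenzoin comes from an A-ring α-diazo ketone and a B-ring chromene-6-carbaldehyde by addition, N2 loss and a cationic 1,2-aryl shift.
3. A-ring piece: resorcinol → bis-MOM → ortho-lithiation/prenylation → Ir C–H borylation/oxidation (third oxygen, the future O1) → THP → second ortho-lithiation with ClCH2C(O)N(OMe)Me → diazo ketone.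
4. B-ring piece: resorcinol + prenal (dimethylpyran ring) → ortho-formylation → MOM.
5. Ring order: both benzene rings come from resorcinol. The dimethylpyran ring is made first (B series) and the 4-pyranone ring last.

Assumption: the target SMILES has no stereocentre and no stereogenic double bond, so the compound is achiral and nothing has to be set. Stereocentres in intermediates (the THP acetal carbon and the chain carbons of the key adducts) are unspecified mixtures and vanish before the end.

**Step 1**
Reactants: 1 resorcinol (benzene-1,3-diol)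
Product: 2 1,3-bis(methoxymethoxy)benzene
Conditions: MOMCl (2.5 equiv), iPr2NEt (3 equiv), CH2Cl2, 0 °C → rt
Reagents that add atoms: chloromethyl methyl ether (MOMCl), COCCl
Why: O-alkylation of both phenols (MOM acetal formation) gives base-stable groups that direct lithiation and all fall off together at the end.

**Step 2**
Reactants: 2 1,3-bis(methoxymethoxy)benzene; 3 prenyl bromide (1-bromo-3-methylbut-2-ene)
Product: 5 1,3-bis(methoxymethoxy)-2-(3-methylbut-2-en-1-yl)benzene, via 2-lithio-1,3-bis(methoxymethoxy)benzene 4 (not isolated)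
Conditions: n-BuLi (1.15 equiv), THF, 0 °C → rt, 1.5 h; CuI (10 mol %), then 3, −78 °C → rt
Reagents that add atoms: n-butyllithium, [Li]CCCC (supplies the Li of intermediate 4 only)
Why: Directed ortho-metalation lithiates only the C2–H between the two coordinating OMOM groups, and the Cu-assisted aryllithium 4 displaces bromide at the primary carbon of 3 (SN2 allylation), which places the prenyl group between the future O5 and O7.

**Step 3**
Reactants: 5 1,3-bis(methoxymethoxy)-2-(3-methylbut-2-en-1-yl)benzene
Product: 7 3,5-bis(methoxymethoxy)-4-(3-methylbut-2-en-1-yl)phenol, via aryl pinacol boronate 6 (not isolated)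
Conditions: [Ir(OMe)(cod)]2 (1.5 mol %), dtbpy (3 mol %), B2pin2 (0.6 equiv), THF, 60 °C; then aq NaOH, 30 % H2O2, 0 °C → rt
Reagents that add atoms: hydrogen peroxide, OO; bis(pinacolato)diboron, CC1(C)OB(OC1(C)C)B1OC(C)(C)C(C)(C)O1 (supplies the Bpin of intermediate 6 only)
Why: Sterically governed Ir-catalysed aromatic C–H borylation (Hartwig–Miyaura type) can only reach C5–H, the one ring C–H without an ortho substituent, and basic peroxide then turns the C–B bond of 6 into C–O (boronate oxidation) without touching the unactivated trisubstituted alkene or the MOM ethers, so the third oxygen arrives as the only free OH.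

**Step 4**
Reactants: 7 3,5-bis(methoxymethoxy)-4-(3-methylbut-2-en-1-yl)phenol
Product: 8 2-[3,5-bis(methoxymethoxy)-4-(3-methylbut-2-en-1-yl)phenoxy]tetrahydro-2H-pyran (racemic acetal carbon)
Conditions: 3,4-dihydro-2H-pyran (1.5 equiv), PPTS (5 mol %), CH2Cl2, rt
Reagents that add atoms: 3,4-dihydro-2H-pyran, C1=COCCC1
Why: Acid-catalysed addition of the phenol to the enol ether (THP acetal formation) spares MOM and prenyl and tags the future O1 with a group that directs lithiation and is cleaved far faster than MOM; the new acetal centre is racemic and is lost later.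

**Step 5**
Reactants: 8 the THP ether; 9 2-chloro-N-methoxy-N-methylacetamide
Product: 11 2-chloro-1-[2,4-bis(methoxymethoxy)-3-(3-methylbut-2-en-1-yl)-6-(tetrahydro-2H-pyran-2-yloxy)phenyl]ethan-1-one, via aryllithium (Li between OTHP and OMOM) 10 (not isolated)
Conditions: n-BuLi (1.1 equiv), THF, 0 °C, 1 h; then 9 (1.3 equiv), −78 °C; sat. aq NH4Cl at −78 °C
Reagents that add atoms: n-butyllithium, [Li]CCCC (supplies the Li of intermediate 10 only)
Why: A second directed ortho-metalation takes one of the two equivalent ring C–H (each flanked by OTHP and OMOM) and is followed by a Weinreb ketone synthesis, whose chelated tetrahedral adduct holds until the cold quench so that neither over-addition nor chloride displacement occurs.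

**Step 6**
Reactants: 11 the α-chloro ketone
Product: 12 2-diazo-1-[2,4-bis(methoxymethoxy)-3-(3-methylbut-2-en-1-yl)-6-(tetrahydro-2H-pyran-2-yloxy)phenyl]ethan-1-one
Conditions: TsNHNHTs (2 equiv), DBU (5 equiv), NaI (10 mol %), THF, 0 °C
Reagents that add atoms: N,N′-ditosylhydrazine, Cc1ccc(cc1)S(=O)(=O)NNS(=O)(=O)c1ccc(C)cc1
Why: N-alkylation of the ditosylhydrazine anion by the reactive α-halo ketone and two base-induced sulfinate eliminations (Bamford–Stevens type) give the diazo ketone under non-acidic conditions that all acetals and the alkene tolerate.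

**Step 7**
Reactants: 1 resorcinol; 13 3-methylbut-2-enal (prenal)
Product: 14 2,2-dimethyl-2H-chromen-7-ol
Conditions: 1 (2 equiv), ethylenediammonium diacetate (10 mol %), xylene, 140 °C, Dean–Stark
Reagents that add atoms: none
Why: The amine-salt-catalysed formal [3+3] chromene annulation (Knoevenagel-type C-alkylation at the unhindered C4 of resorcinol, dehydration, oxa-6π ring closure) gives mainly the 7-ol, and the minor 5-ol and bis-chromene are removed by chromatography.

**Step 8**
Reactants: 14 2,2-dimethyl-2H-chromen-7-ol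
Product: 15 7-hydroxy-2,2-dimethyl-2H-chromene-6-carbaldehyde
Conditions: MgCl2 (2 equiv), Et3N (4 equiv), (CH2O)n (6 equiv), MeCN, reflux; cold 1 M HCl work-up
Reagents that add atoms: paraformaldehyde (as formaldehyde), C=O
Why: Magnesium-phenolate-directed ortho-formylation (Casnati–Skattebøl) is ortho-specific and takes the open C6 rather than C8, which is wedged between two oxygens, while a second formaldehyde accepts the hydride (Oppenauer type).

**Step 9**
Reactants: 15 7-hydroxy-2,2-dimethyl-2H-chromene-6-carbaldehyde
Product: 16 7-(methoxymethoxy)-2,2-dimethyl-2H-chromene-6-carbaldehyde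
Conditions: MOMCl (1.5 equiv), iPr2NEt (2 equiv), CH2Cl2, 0 → 40 °C
Reagents that add atoms: chloromethyl methyl ether (MOMCl), COCCl
Why: O-alkylation (MOM acetal) masks the future 2′-OH so that it cannot trap the formyl group as a benzofuran in step 10.

**Step 10**
Reactants: 12 the α-diazo ketone; 16 the MOM-protected chromene-6-carbaldehyde
Product: 20 krausianone 2, via β-hydroxy-α-diazonium ketone 17 (not isolated), via 2-aryl-3-oxopropanal (α-formyl deoxybenzoin) 18 (not isolated), via tri-MOM isoflavone 19 (not isolated)
Conditions: 16 (1.3 equiv), HBF4·OEt2 (10 mol %), CH2Cl2, −78 °C, 12 added over 1 h, → −20 °C; then MeOH, HCl (to 1 M), rt 1 h, then 40 °C, 4 h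
Reagents that add atoms: none
Why: Proposed new method: the acid-activated, electron-rich aldehyde 16 is attacked by the nucleophilic diazo carbon of 12 to give 17, in which loss of N2 is driven by anti-periplanar migration of the 2,4-dioxygenated aryl group from the carbinol carbon to Cα (a cationic semipinacol/Tiffeneau–Demjanov-type 1,2-aryl shift through a phenonium-like transition state with the carbinol oxygen pushing), so that C2–C3 and then C3–C1′ are formed and 18 results; methanolic acid at rt then removes the far more labile THP first, the freed O1–H adds to the formyl group and water is lost to give 19 (hence only the 6-prenyl isomer), and warming cleaves the three MOM ethers; the closest known reaction type is the Brønsted- or iron-Lewis-acid-catalysed reaction of aromatic aldehydes with ethyl diazoacetate that gives 3-hydroxy-2-arylacrylates by 1,2-aryl shift (the aryl-shift branch of the Roskamp homologation, best with electron-rich aryl groups), which to my knowledge has not been shown for α-diazo ketones or used to close an isoflavone; no oxidant is present, so both C=C bonds stay untouched, any epoxy ketone formed by O-closure of 17 would funnel to the same 18 by acid-induced 1,2-acyl shift, and no stereocentre survives.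

**Compound list**
1 | resorcinol | Oc1cccc(O)c1 | starting material
2 | 1,3-bis(methoxymethoxy)benzene | COCOc1cccc(OCOC)c1 | intermediate
3 | prenyl bromide | CC(C)=CCBr | starting material
4 | 2-lithio-1,3-bis(methoxymethoxy)benzene | [Li]c1c(OCOC)cccc1OCOC | intermediate (not isolated)
5 | 1,3-bis(methoxymethoxy)-2-(3-methylbut-2-en-1-yl)benzene | COCOc1cccc(OCOC)c1CC=C(C)C | intermediate
6 | 2-[3,5-bis(methoxymethoxy)-4-(3-methylbut-2-en-1-yl)phenyl]-4,4,5,5-tetramethyl-1,3,2-dioxaborolane | COCOc1cc(B2OC(C)(C)C(C)(C)O2)cc(OCOC)c1CC=C(C)C | intermediate (not isolated)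
7 | 3,5-bis(methoxymethoxy)-4-(3-methylbut-2-en-1-yl)phenol | COCOc1cc(O)cc(OCOC)c1CC=C(C)C | intermediate
8 | 2-[3,5-bis(methoxymethoxy)-4-(3-methylbut-2-en-1-yl)phenoxy]tetrahydro-2H-pyran (racemic) | COCOc1cc(OC2CCCCO2)cc(OCOC)c1CC=C(C)C | intermediate
9 | 2-chloro-N-methoxy-N-methylacetamide | CON(C)C(=O)CCl | starting material
10 | aryllithium from 8 (Li between OTHP and OMOM) | [Li]c1c(OCOC)c(CC=C(C)C)c(OCOC)cc1OC1CCCCO1 | intermediate (not isolated)
11 | 2-chloro-1-[2,4-bis(methoxymethoxy)-3-(3-methylbut-2-en-1-yl)-6-(tetrahydro-2H-pyran-2-yloxy)phenyl]ethan-1-one | ClCC(=O)c1c(OCOC)c(CC=C(C)C)c(OCOC)cc1OC1CCCCO1 | intermediate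
12 | 2-diazo-1-[2,4-bis(methoxymethoxy)-3-(3-methylbut-2-en-1-yl)-6-(tetrahydro-2H-pyran-2-yloxy)phenyl]ethan-1-one | [N-]=[N+]=CC(=O)c1c(OCOC)c(CC=C(C)C)c(OCOC)cc1OC1CCCCO1 | intermediate
13 | 3-methylbut-2-enal (prenal) | CC(C)=CC=O | starting material
14 | 2,2-dimethyl-2H-chromen-7-ol | CC1(C)C=Cc2ccc(O)cc2O1 | intermediate
15 | 7-hydroxy-2,2-dimethyl-2H-chromene-6-carbaldehyde | CC1(C)C=Cc2cc(C=O)c(O)cc2O1 | intermediate
16 | 7-(methoxymethoxy)-2,2-dimethyl-2H-chromene-6-carbaldehyde | CC1(C)C=Cc2cc(C=O)c(OCOC)cc2O1 | intermediate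
17 | β-hydroxy-α-diazonium ketone (cation, mixture of diastereomers) | O=C(C([N+]#N)C(O)c1cc2C=CC(C)(C)Oc2cc1OCOC)c1c(OCOC)c(CC=C(C)C)c(OCOC)cc1OC1CCCCO1 | intermediate (not isolated)
18 | 3-[2,4-bis(methoxymethoxy)-3-prenyl-6-(THP-oxy)phenyl]-2-[7-(methoxymethoxy)-2,2-dimethyl-2H-chromen-6-yl]-3-oxopropanal (enolisable, stereo-undefined) | O=CC(c1cc2C=CC(C)(C)Oc2cc1OCOC)C(=O)c1c(OCOC)c(CC=C(C)C)c(OCOC)cc1OC1CCCCO1 | intermediate (not isolated)
19 | 5,7-bis(methoxymethoxy)-3-[7-(methoxymethoxy)-2,2-dimethyl-2H-chromen-6-yl]-6-(3-methylbut-2-en-1-yl)-4H-chromen-4-one | COCOc1cc2occ(-c3cc4C=CC(C)(C)Oc4cc3OCOC)c(=O)c2c(OCOC)c1CC=C(C)C | intermediate (not isolated)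
20 | krausianone 2, 5,7-dihydroxy-3-(7-hydroxy-2,2-dimethyl-2H-chromen-6-yl)-6-(3-methylbut-2-en-1-yl)-4H-chromen-4-one (achiral) | CC(C)=CCc1c(O)cc2occ(-c3cc4c(cc3O)OC(C)(C)C=C4)c(=O)c2c1O | target

**Step count**
Total: 10 steps. Longest linear sequence: 7 steps (steps 1–6 and 10).

**Steps most likely to fail**

*Step 10 (the proposed new step).* There are three risks:
- A 1,2-hydride shift in 17 could compete with the aryl shift. It leads to the 1,3-diketone and then a flavone.
- 12 could be protonated at carbon and captured by an ortho acetal oxygen, which gives a benzofuran-3(2H)-one.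
- The THP group could be lost before C–C bond formation.

The fallback uses known chemistry. It sets out from 11 and 16 and comes back at 18, so step 6 is not needed and the step count stays the same. Darzens condensation of 11 with 16 (KOtBu, THF, −78 → 0 °C) gives the racemic trans-chalcone epoxide F1. BF3·OEt2 (CH2Cl2, −78 °C) ionises its benzylic C–O bond and the aroyl group migrates. This is the House–Meinwald 1,2-acyl shift, the classical chalcone-epoxide entry to isoflavones, and it gives 18. The methanolic HCl stage of step 10 then takes 18 to 20.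

*Step 5.* The doubly ortho-alkoxylated benzylic/allylic CH2 of the prenyl group could be lithiated instead of the ring. The hindered aryllithium could also enolise 9 rather than add to it. The fallback replaces deprotonation by halogen–metal exchange. It sets out from 7 and comes back at 11.
- Iodination of the activated ring (NIS, CH2Cl2, −40 °C; the two free ring positions are equivalent) gives 2-iodo-3,5-bis(methoxymethoxy)-4-prenylphenol F2.
- DHP/PPTS gives its THP ether F3.
- iPrMgCl·LiCl (THF, −20 °C) gives the arylmagnesium chloride F4.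
- F4 is acylated with 9 to give 11.

*Step 3.* The Ir/boryl system could hydroborate, isomerise or borylate the prenyl alkene. The fallback brings the alkene in only after the Ir step. It sets out from 2 and comes back at 7, replacing steps 2 and 3.
- Borylation of 2 under the same catalyst gives 2-[3,5-bis(methoxymethoxy)phenyl] pinacol boronate F5.
- NaOH/H2O2 gives 3,5-bis(methoxymethoxy)phenol F6.
- n-BuLi (2.2 equiv, THF, 0 °C) gives the O,C-dilithio species F7, with the carbon lithiated between the two OMOM groups because the phenoxide deactivates its own ortho sites.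
- CuI (10 mol %) and 3 at −78 °C → rt alkylate the carbon only, which gives 7 after an NH4Cl quench.

**Further compounds**
F1 | step 10 | rac-trans-[2,4-bis(methoxymethoxy)-3-prenyl-6-(THP-oxy)phenyl]{3-[7-(methoxymethoxy)-2,2-dimethyl-2H-chromen-6-yl]oxiran-2-yl}methanone (THP centre unspecified) | O=C([C@@H]1O[C@H]1c1cc2C=CC(C)(C)Oc2cc1OCOC)c1c(OCOC)c(CC=C(C)C)c(OCOC)cc1OC1CCCCO1
F2 | step 5 | 2-iodo-3,5-bis(methoxymethoxy)-4-(3-methylbut-2-en-1-yl)phenol | COCOc1cc(O)c(I)c(OCOC)c1CC=C(C)C
F3 | step 5 | 2-[2-iodo-3,5-bis(methoxymethoxy)-4-(3-methylbut-2-en-1-yl)phenoxy]tetrahydro-2H-pyran | COCOc1cc(OC2CCCCO2)c(I)c(OCOC)c1CC=C(C)C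
F4 | step 5 | [2,4-bis(methoxymethoxy)-3-prenyl-6-(THP-oxy)phenyl]magnesium chloride | COCOc1cc(OC2CCCCO2)c([Mg]Cl)c(OCOC)c1CC=C(C)C
F5 | step 3 | 2-[3,5-bis(methoxymethoxy)phenyl]-4,4,5,5-tetramethyl-1,3,2-dioxaborolane | COCOc1cc(B2OC(C)(C)C(C)(C)O2)cc(OCOC)c1
F6 | step 3 | 3,5-bis(methoxymethoxy)phenol | COCOc1cc(O)cc(OCOC)c1
F7 | step 3 | lithium 4-lithio-3,5-bis(methoxymethoxy)phenoxide | [Li]Oc1cc(OCOC)c([Li])c(OCOC)c1
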